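(The runs are calculated with constants of no real substance; noise was put on by code.)

Follow the E.

| flask | E | Z | remark | time |
|---|---|---|---|---|
| north | 0.010 M | 0.0102 M | run made earlier |  |
| south | 0.0067 M | 0.0102 M | run made earlier |  |
| east | 0.015 M | 0.0102 M | run made earlier |  |
| zeta | 0.010 M | 0.0102 M (fed, over 5.0 min) | all else is in the flask from the start; the feed brings no volume worth counting | 6.0 min |
| eta | 0.010 M (fed, over 5.0 min) | 0.0102 M | all else is in the flask from the start; the feed brings no volume worth counting | 6.0 min |
| theta | 0.010 M | 0.0102 M | everything together at the start | 6.0 min |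

| run | time / min | G / % |
|---|---|---|
| north | 0.333 | 66.8 |
| north | 0.833 | 66.8 |
| north | 1.50 | 64.4 |
| north | 2.50 | 59.8 |
| north | 4.00 | 53.6 |
| south | 0.500 | 81.2 |
| south | 1.50 | 79.2 |
| south | 3.00 | 73.3 |
| south | 4.00 | 69.2 |
| south | 6.00 | 63.4 |
| east | 0.500 | 44.1 |
| east | 1.50 | 33.1 |
| east | 3.00 | 27.1 |
| east | 4.00 | 23.7 |
| east | 6.00 | 20.1 |

(scatter of a reading: 0.3 percentage points)

- percentages count the E that a species holds: one J counts as two
- steps thought possible: E + Z -> G + Q; G + Q -> D; Z -> L; E + G -> J

- the flask with the highest amount of G, in percent of the E charged ("all alike" if they lie within 1.5 percentage points) (zeta / eta / theta / all alike)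
- final G, as a percentage of the E charged, in zeta
- final G, as a percentage of the E charged, in eta
- final G, as a percentage of the E charged, in theta

E is the limiting reagent: its charge of 0.010 M lies below the 0.0102 M of Z. So you keep books on the E charged, and north, with theta's charges, opens the ledger.

In north, G falls from 66.8% at 0.833 min to 53.6% at 4.00 min. I read that fall as G meeting Q to give D, with the curve of Q replaced by its mean. So 0.0695 min⁻¹ is the drain, the pseudo-first-order fraction of G lost to D per minute. Its time constant is 14.4 min.

Now the entries, as I reckon them. Run the drain back to the start, and north has made 70.8% as G. The other 29.2% sits in J. Theta repeats north, so at 6.0 min it holds 46.6% in G and 24.2% in D, and the books close.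

In eta, E enters steadily, so G has a mean age of 3.50 min. With the same share in J, that leaves 55.5% in G. Averaging over every birth time instead of the mean age shifts this by 0.28 percentage points, against a scatter of 0.3 points. In zeta, Z is the one fed, and I reckon nothing there.

The forecast names eta, with 29% in zeta, 55% in eta and 47% in theta, holding that “selectivity depends only on the ratio G/Z, so feeding E leaves it unchanged”.

    E + Z → G + Q (k = 1200 L mol⁻¹ min⁻¹)
    G + Q → D (k = 9.40 L mol⁻¹ min⁻¹)
    Z → L (k = 0.0680 min⁻¹)
    E + G → J (k = 190 L mol⁻¹ min⁻¹)

Zeta gives 24.9%, eta 49.7% and theta 47.7%, against the ledger's 46.6% for theta, so eta leads by 2 points, more than the margin of 1.5 points. Theta closes with 29.0% in J, less than the 37.0% of eta. In eta, E with Z uses Z 5.0 times as fast as Z to L at 2.24 min, and 2.6 times as fast at 6.00 min. The drain carries eta's G to 37.6% by 10 min, and that neighbour flask holds 38.9%.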